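At the earliest birch reading, 2.50 min, left-handed substrate has fallen to 41.0% while right-handed substrate stands at 49.3%, so the excess asked for grows with the left-handed product formed.

all flasks: free catalyst 4.1 mM; added ligand 3.2 mM

| flask | left-handed substrate | right-handed substrate | partner | protic impurity | remark | time |
|---|---|---|---|---|---|---|
| birch | 0.10 M | 0.10 M | 0.030 M | 0.030 M | run made earlier |  |
| cedar | 0.10 M | 0.10 M | 0.12 M | 0.030 M | run made earlier |  |
| elm | 0.050 M | 0.050 M | 0.060 M | 0.030 M | run made earlier |  |
| flask | 0.10 M | 0.10 M | 0.0600 M | 0.0300 M |  | 30 min |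

| run | time / min | right-handed substrate / % | left-handed substrate / % | left-handed product / % |
|---|---|---|---|---|
| birch | 2.50 | 49.3 | 41.0 | 6.0 |
| birch | 8.00 | 50.1 | 37.7 | 9.5 |
| birch | 12.0 | 49.7 | 39.3 | 12.2 |
| birch | 20.0 | 48.6 | 37.2 | 10.5 |
| birch | 30.0 | 48.2 | 39.1 | 12.5 |
| birch | 40.0 | 48.3 | 36.3 | 12.5 |
| cedar | 6.00 | 49.3 | 10.7 | 38.2 |
| cedar | 12.0 | 49.7 | 4.5 | 44.4 |
| cedar | 20.0 | 49.4 | 3.9 | 43.9 |
| cedar | 25.0 | 49.0 | 3.4 | 44.2 |
| cedar | 30.0 | 48.9 | 1.7 | 46.0 |
| cedar | 40.0 | 48.0 | 2.6 | 47.2 |
| elm | 3.00 | 47.0 | 19.2 | 28.7 |
| elm | 5.00 | 47.5 | 15.1 | 35.3 |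
| elm | 10.0 | 47.4 | 8.7 | 39.1 |
| elm | 20.0 | 48.4 | 6.5 | 42.8 |
| elm | 40.0 | 50.1 | 7.6 | 45.0 |

(each reading ± 1 percentage point)

- whether the excess of right-handed substrate over left-handed substrate among what is left of the two reaches 80% by 30 min (yes / no)
- the highest excess of right-handed substrate over left-handed substrate among what is left of the two up to 30 min

- free catalyst is single-handed; left-handed substrate and right-handed substrate are mirror images of each other, charged as a racemate, each of them at the stated concentration
- the earlier runs were read with a standard deviation of 1 percentage point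

In birch the left-handed product stalls while left-handed substrate remains: at 30.0 min that run holds 39.1% of the substrate. We therefore treat partner as the limiting reagent, at one partner per product, and define the partner yield as stalled left-handed product per partner charged. It reads 0.750 in elm and 0.833 in birch. With right-handed substrate intact, a product y from a charge c of each hand gives an excess y/(2c − y). In this flask the asked excess takes 0.0889 M of product, more than the 0.0600 M of partner charged, so we say no. Applied to this flask, the two yields give an estimated top excess of 29.0% to 33.3%.

The forecast says no, with a top of 34%, holding that “the endpoint is set by the partner, not by time”.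

The flask gives no, with a top of 31.1%.

    free catalyst + left-handed substrate ⇌ catalyst intermediate A (K = 230 /M, k = 190 /M/s)
    free catalyst + right-handed substrate ⇌ catalyst intermediate B (K = 64.0 /M, k = 50.0 /M/s)
    partner + catalyst intermediate A → free catalyst + left-handed product (k = 1.80 /M/s)
    partner + catalyst intermediate B → free catalyst + right-handed product (k = 0.0240 /M/s)
    free catalyst + added ligand ⇌ idle complex (K = 73.0 /M, k = 1.40 /M/s)
    partner + protic impurity → quenched reagent (k = 0.0670 /M/s)
    2 free catalyst ⇌ resting dimer (K = 2900 /M, k = 6.10 /M/s)

At 30.0 min this flask has 0% of its partner left and 52% of its left-handed substrate, with 0.0139 M of quenched reagent. Its left-handed product, 22.9% of both substrates charged, is a partner yield of 0.763. For a neighbouring flask, like this one but charged with 0.24 M of partner, the elm yield reckons 0.180 M of product, more than its 0.10 M of left-handed substrate, so we expect the limiting reagent to change. In that flask, at 30.0 min, left-handed substrate stands at 0% with 40.9% of the partner left, and the top reaches 100%.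

All runs stem from a simulated flask on assumed constants; noise was put on by code.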